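The rate constants are assumed; no experiment stands behind them.

Reciprocal seconds are the unit I reckon in for the quick number you ask for on these flasks.

the same everywhere: solid substrate 0.050 M; partner 0.125 M (fed, over 3.0 s); capture agent 0.0500 M; time 1.0 min
- Thursday's: temperature 35 °C; the fed solution adds 0.25 times the starting volume
- Wednesday's: temperature 65 °C; the fed solution adds 0.25 times the starting volume
- Sunday's: temperature 95 °C; the fed solution adds 0.25 times the starting volume

- the best flask by amount of target, in percent of the solid substrate charged; "all alike" if 1.5 percentage points covers them all (Thursday's / Wednesday's / Sunday's / all alike)
- amount of target at the end, in percent of the solid substrate charged, Thursday's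
- amount of target at the end, in percent of the solid substrate charged, Wednesday's
- amount of target at the end, in percent of the solid substrate charged, Sunday's

- percentages count the solid substrate that a species holds: one homo product counts as two
- two of one species on the left: rate k times its square, two consumed each time
- every charge counts on the volume at the start, and the solution that is fed holds the whole dose
- solid, in amounts per volume of the solution: solid substrate
- the list of constants is for 35 °C, to be carried to other temperatures by the activation energies
- at the start none of the solid substrate is in solution
- what has only dissolved of solid substrate counts as not reacted

    starting material → open intermediate (k1 = 0.17 /s, Ea1 = 76.0 kJ/mol)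
    partner → second intermediate (k2 = 0.031 /s, Ea2 = 87.0 kJ/mol)
    open intermediate + second intermediate → target (k3 = 0.17 /M/s, Ea3 = 40.0 kJ/mol)
    2 open intermediate → homo product (k4 = 0.023 /M/s, Ea4 = 59.0 kJ/mol)
    partner → decomposition product (k5 = 8.1 × 10⁻⁵ /s, Ea5 = 90.0 kJ/mol)
    solid substrate ⇌ starting material, rate k6*(cs6 - [starting material]) while solid is left; crystals form when [starting material] > cs6 (cs6 = 4.1 mM, k6 = 0.44 /s)
    open intermediate + capture agent → trapped intermediate (k7 = 0.043 /M/s, Ea7 = 68.0 kJ/mol)
    (constants at 35 °C)

Of the exits of open intermediate I set two against each other: coupling with second intermediate to give target (0.17 /M/s, 40.0 kJ/mol), and capture to give trapped intermediate (0.043 /M/s, 68.0 kJ/mol). After the feed, c(second intermediate) can reach 0.100 M and c(capture agent) stands at 0.0400 M. Holding both steady makes each exit pseudo-first-order, so at 35 °C coupling runs at 0.0170 /s and capture at 0.00172 /s. Their quotient, coupling over capture, is the selectivity factor S, here 9.88.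

I work in decimal logarithms, where S starts at 0.995. Capture has the steeper activation energy, so heat subtracts from that logarithm: 0.421 at 65 °C and 0.774 at 95 °C. That leaves S at 3.75 for Wednesday's and 1.66 for Sunday's, and the coupling share S/(1+S) at 78.9% and 62.4%.

Heat also shortens the wait. The reciprocal of the two rates added is 53.4 s in Thursday's and 11.6 s in Wednesday's, against a reading at 60 s. Open intermediate present from the first moment of Thursday's would still keep 32.5% of itself at the reading, so I expect that flask to be unfinished. I commit to Wednesday's as best, with target somewhat under its share, Sunday's under its own, and Thursday's lowest, without a figure.

The forecast also names Wednesday's, with 20% for Thursday's, 69% for Wednesday's and 61% for Sunday's. Its ground for the hot flasks is that “capture (the higher activation energy) takes a growing share from the target coupling”. It gives Thursday's a number where I give none.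

The simulation gives 18.2% for Thursday's, 70.6% for Wednesday's and 61.6% for Sunday's, so Wednesday's is best, as the forecast has it.

Thursday's still holds 50.7% as open intermediate at 1.00 min, and left until 10.0 min it reaches 84.2% target, so at the reading it is an unfinished flask. In Wednesday's, target over trapped intermediate reads 3.50 at 1.00 min, against my S of 3.75.

The same reckoning on Thursday's flask run at 50 °C takes 0.220 off the logarithm, so S is 5.95. The run gives target over trapped intermediate of 5.22, with 59.5% target and 24.7% still open intermediate.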